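**Retrosynthetic overview**
1. 21 ⇒ 16: global MOM removal, preceded by two twofold aryllithium functionalisations (2 × acetyl, 2 × prenyl) of a pentakis-MOM diarylalkane core. The two open CH positions of each ring are equivalent, so only one regioisomer can form.
2. 16 ⇒ 15 ⇒ 13 + 12 (key step): the CH–CH2 bond is cut. The electrophilic methide carbon of an o-quinone methide is joined to the formyl carbon of isobutyraldehyde, which acts as a carbanion equivalent in its N-trityl hydrazone. A chiral phosphoric acid sets the only stereocentre, and N2 and trityl leave tracelessly.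
3. 13 ⇒ 7 ⇒ 5 + 2: the aryllithium from 5-methoxyresorcinol bis-MOM ether adds to the bis-MOM ether of 2,4,6-trihydroxybenzaldehyde.
4. No ring is formed. Both benzene rings are bought intact (ring A from 5-methoxyresorcinol, ring B from 2,4,6-trihydroxybenzaldehyde).

The TRIP enantiomer is chosen to deliver the (R)-methine of 15. The sense of induction must be checked on the first run.

**Step 1**
Reactants: 1 2,4,6-trihydroxybenzaldehyde
Product: 2 2-hydroxy-4,6-bis(methoxymethoxy)benzaldehyde
Conditions: MOMCl (2.2 equiv), i-Pr2NEt (2.5 equiv), CH2Cl2, 0 → 23 °C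
Reagents that add atoms: chloromethyl methyl ether (MOMCl), COCCl
Why: Williamson-type O-alkylation in which the 4-OH and one ortho-OH react, while the last ortho-OH is held in a strong hydrogen bond to the formyl oxygen and stays free at this stoichiometry; no stereocentre.

**Step 2**
Reactants: 3 5-methoxyresorcinol
Product: 4 1-methoxy-3,5-bis(methoxymethoxy)benzene
Conditions: MOMCl (2.5 equiv), i-Pr2NEt (3 equiv), CH2Cl2, 0 → 23 °C
Reagents that add atoms: chloromethyl methyl ether (MOMCl), COCCl
Why: The same Williamson-type ether formation on two unhindered, non-chelated phenols; no stereocentre.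

**Step 3**
Reactants: 4 1-methoxy-3,5-bis(methoxymethoxy)benzene, 2 2-hydroxy-4,6-bis(methoxymethoxy)benzaldehyde
Product: 7 (±)-[2-hydroxy-4,6-bis(methoxymethoxy)phenyl][4-methoxy-2,6-bis(methoxymethoxy)phenyl]methanol, via aryllithium 5 (not isolated), via sodium phenolate 6 (not isolated)
Conditions: 4 (1.2 equiv), n-BuLi (1.15 equiv), THF, 0 → 23 °C, 1 h; separately 2, NaH (1.05 equiv), THF, 0 °C; combine at −78 → 0 °C; H2O quench; Et3N-deactivated silica
Reagents that add atoms: none
Why: Directed ortho-metalation occurs at the carbon flanked by both chelating OMOM groups (para to OMe), and 1,2-addition of an aryllithium to a salicylaldehyde phenolate is the standard entry to o-hydroxybenzhydrols; the carbinol centre is racemic and is erased in step 5.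

**Step 4**
Reactants: 8 trityl chloride, 9 hydrazine hydrate, 10 isobutyraldehyde
Product: 12 (E)-isobutyraldehyde N-tritylhydrazone, via tritylhydrazine 11 (not isolated)
Conditions: 8, N2H4·H2O (10 equiv), THF, 23 °C; brine wash of the organic layer; then 10 (1.1 equiv), MgSO4, 0 → 23 °C; recrystallise
Reagents that add atoms: none
Why: SN1 tritylation of excess hydrazine followed by hydrazone condensation gives the crystalline E-hydrazone, in which trityl shields nitrogen and leaves the azomethine carbon as the nucleophilic (aza-enamine) site.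

**Step 5 (key step)**
Reactants: 7 (±)-[2-hydroxy-4,6-bis(methoxymethoxy)phenyl][4-methoxy-2,6-bis(methoxymethoxy)phenyl]methanol, 12 (E)-isobutyraldehyde N-tritylhydrazone
Product: 15 2-{(1R)-1-[4-methoxy-2,6-bis(methoxymethoxy)phenyl]-3-methylbutyl}-3,5-bis(methoxymethoxy)phenol, via o-quinone methide 13 (not isolated), via trityl diazene 14 (not isolated)
Conditions: 7 added over 6 h to 12 (2 equiv), TRIP (10 mol %, whichever enantiomer leads to (R)-15), 4 Å MS, PhMe, −30 °C, then 24 h; 2,6-lutidine (0.2 equiv), PhSH (5 equiv), −30 → 40 °C until N2 evolution stops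
Reagents that add atoms: none
Why: Proposed new method: the acid dehydrates 7 to o-quinone methide 13 and binds its (protonated) oxygen and the hydrazone N–H on the two phosphate oxygens, so the azomethine carbon of 12 (the former formyl carbon of isobutyraldehyde, here a carbanion equivalent) attacks one face of the electrophilic methide carbon in a closed aza-ene transition state and sets the (R)-stereocentre, with N-attack blocked by trityl and enamine-type α-attack blocked by the quaternary centre it would create; trityl diazene 14 then loses N2 on warming and the secondary alkyl radical is capped by PhSH (about 10^8 M-1 s-1, faster than a 1,2-aryl shift), which delivers the CH2 without a separate deoxygenation; the closest known reaction types are chiral phosphoric acid catalysed conjugate additions of N–H π-nucleophiles such as enamides to in situ o-quinone methides, aza-ene additions of N-tert-butyl hydrazones as acyl anion equivalents under hydrogen-bond catalysis, and reductive C–C bond formation with lithiated aldehyde trityl hydrazones whose diazene adducts lose N2 in the presence of a thiol.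

**Step 6**
Reactants: 15 2-{(1R)-1-[4-methoxy-2,6-bis(methoxymethoxy)phenyl]-3-methylbutyl}-3,5-bis(methoxymethoxy)phenol
Product: 16 (S)-1-[4-methoxy-2,6-bis(methoxymethoxy)phenyl]-3-methyl-1-[2,4,6-tris(methoxymethoxy)phenyl]butane
Conditions: NaH (1.3 equiv), MOMCl (1.5 equiv), THF/DMF, 0 °C
Reagents that add atoms: chloromethyl methyl ether (MOMCl), COCCl
Why: Williamson-type MOM ether formation masks the only acidic proton before the organolithium steps; the phenolate cannot fragment because ring A is fully etherified, so the stereocentre is untouched (the descriptor changes from R to S only through CIP ranking).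

**Step 7**
Reactants: 16 (S)-1-[4-methoxy-2,6-bis(methoxymethoxy)phenyl]-3-methyl-1-[2,4,6-tris(methoxymethoxy)phenyl]butane
Product: 18 (S)-1-[4-methoxy-2,6-bis(methoxymethoxy)-3-(3-methylbut-2-enyl)phenyl]-3-methyl-1-[2,4,6-tris(methoxymethoxy)-3-(3-methylbut-2-enyl)phenyl]butane, via dilithioarene 17 (not isolated)
Conditions: n-BuLi (2.4 equiv), TMEDA (2.4 equiv), THF, 0 °C, 1.5 h; CuBr·SMe2 (10 mol %), prenyl bromide (3 equiv), −78 → 0 °C
Reagents that add atoms: prenyl bromide (1-bromo-3-methylbut-2-ene), CC(C)=CCBr
Why: Twofold directed ortho-metalation puts one lithium on each ring at a CH flanked by two oxygen donors (a second lithiation of the same ring is much slower), ring rotation makes the two open positions of each ring equivalent so one regioisomer results, and Cu-catalysed SN2 allylation follows; the crowded diarylmethine C–H is not deprotonated.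

**Step 8**
Reactants: 18 (S)-1-[4-methoxy-2,6-bis(methoxymethoxy)-3-(3-methylbut-2-enyl)phenyl]-3-methyl-1-[2,4,6-tris(methoxymethoxy)-3-(3-methylbut-2-enyl)phenyl]butane
Product: 20 (S)-1-[3-acetyl-4-methoxy-2,6-bis(methoxymethoxy)-5-(3-methylbut-2-enyl)phenyl]-1-[3-acetyl-2,4,6-tris(methoxymethoxy)-5-(3-methylbut-2-enyl)phenyl]-3-methylbutane, via dilithioarene 19 (not isolated)
Conditions: n-BuLi (2.5 equiv), THF, −20 → 0 °C, 1 h; MeC(O)N(OMe)Me (4 equiv), −78 → 0 °C; H2O
Reagents that add atoms: N-methoxy-N-methylacetamide, CC(=O)N(C)OC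
Why: A second twofold directed ortho-metalation takes the last ring CH of each arene (complex-induced proximity of the flanking OMOM/OMe groups outruns deprotonation of the prenyl CH2), and the Weinreb ketone synthesis stops at the chelated tetrahedral adduct so no over-addition occurs; the stereocentre is untouched.

**Step 9**
Reactants: 20 (S)-1-[3-acetyl-4-methoxy-2,6-bis(methoxymethoxy)-5-(3-methylbut-2-enyl)phenyl]-1-[3-acetyl-2,4,6-tris(methoxymethoxy)-5-(3-methylbut-2-enyl)phenyl]-3-methylbutane
Product: 21 1-[3-[(1R)-1-[3-acetyl-2,6-dihydroxy-4-methoxy-5-(3-methylbut-2-enyl)phenyl]-3-methylbutyl]-2,4,6-trihydroxy-5-(3-methylbut-2-enyl)phenyl]ethanone (target)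
Conditions: 1 M HCl in MeOH, 0 → 23 °C, monitored; NaHCO3 quench
Reagents that add atoms: none
Why: Acid-catalysed transacetalisation to dimethoxymethane frees all five phenols while the aryl methyl ether survives; at ≤23 °C the acetyl-deactivated rings resist ipso-protonation (retro-Friedel–Crafts racemisation) and the prenyl groups do not close to chromans (the descriptor returns to R by CIP ranking only).

**Compound list**
1 | 2,4,6-trihydroxybenzaldehyde | O=Cc1c(O)cc(O)cc1O | starting material
2 | 2-hydroxy-4,6-bis(methoxymethoxy)benzaldehyde | O=Cc1c(O)cc(OCOC)cc1OCOC | intermediate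
3 | 5-methoxyresorcinol | COc1cc(O)cc(O)c1 | starting material
4 | 1-methoxy-3,5-bis(methoxymethoxy)benzene | COc1cc(OCOC)cc(OCOC)c1 | intermediate
5 | [4-methoxy-2,6-bis(methoxymethoxy)phenyl]lithium | [Li]c1c(OCOC)cc(OC)cc1OCOC | intermediate
6 | sodium 2-formyl-3,5-bis(methoxymethoxy)phenolate | [Na+].[O-]c1cc(OCOC)cc(OCOC)c1C=O | intermediate
7 | (±)-[2-hydroxy-4,6-bis(methoxymethoxy)phenyl][4-methoxy-2,6-bis(methoxymethoxy)phenyl]methanol (racemic) | COc1cc(OCOC)c(C(O)c2c(O)cc(OCOC)cc2OCOC)c(OCOC)c1 | intermediate
8 | trityl chloride | ClC(c1ccccc1)(c1ccccc1)c1ccccc1 | starting material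
9 | hydrazine hydrate | NN.O | starting material
10 | isobutyraldehyde | CC(C)C=O | starting material
11 | tritylhydrazine | NNC(c1ccccc1)(c1ccccc1)c1ccccc1 | intermediate
12 | (E)-isobutyraldehyde N-tritylhydrazone | CC(C)/C=N/NC(c1ccccc1)(c1ccccc1)c1ccccc1 | intermediate
13 | 6-{[4-methoxy-2,6-bis(methoxymethoxy)phenyl]methylidene}-3,5-bis(methoxymethoxy)cyclohexa-2,4-dien-1-one (alkene geometry mobile under acid) | COc1cc(OCOC)c(C=C2C(=O)C=C(OCOC)C=C2OCOC)c(OCOC)c1 | intermediate
14 | 2-{(1R)-1-[4-methoxy-2,6-bis(methoxymethoxy)phenyl]-3-methyl-2-[(E)-trityldiazenyl]butyl}-3,5-bis(methoxymethoxy)phenol (epimers at C2) | COc1cc(OCOC)c([C@H](C(/N=N/C(c2ccccc2)(c2ccccc2)c2ccccc2)C(C)C)c2c(O)cc(OCOC)cc2OCOC)c(OCOC)c1 | intermediate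
15 | 2-{(1R)-1-[4-methoxy-2,6-bis(methoxymethoxy)phenyl]-3-methylbutyl}-3,5-bis(methoxymethoxy)phenol | COc1cc(OCOC)c([C@H](CC(C)C)c2c(O)cc(OCOC)cc2OCOC)c(OCOC)c1 | intermediate
16 | (S)-1-[4-methoxy-2,6-bis(methoxymethoxy)phenyl]-3-methyl-1-[2,4,6-tris(methoxymethoxy)phenyl]butane | COc1cc(OCOC)c([C@H](CC(C)C)c2c(OCOC)cc(OCOC)cc2OCOC)c(OCOC)c1 | intermediate
17 | 3,3'-dilithio derivative of 16 (one Li per ring, each between two oxygen substituents) | COc1c([Li])c(OCOC)c([C@H](CC(C)C)c2c(OCOC)c([Li])c(OCOC)cc2OCOC)c(OCOC)c1 | intermediate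
18 | (S)-1-[4-methoxy-2,6-bis(methoxymethoxy)-3-(3-methylbut-2-enyl)phenyl]-3-methyl-1-[2,4,6-tris(methoxymethoxy)-3-(3-methylbut-2-enyl)phenyl]butane | COc1c(CC=C(C)C)c(OCOC)c([C@H](CC(C)C)c2c(OCOC)c(CC=C(C)C)c(OCOC)cc2OCOC)c(OCOC)c1 | intermediate
19 | dilithio derivative of 18 (Li at the last ring CH of each arene) | COc1c(CC=C(C)C)c(OCOC)c([C@H](CC(C)C)c2c(OCOC)c(CC=C(C)C)c(OCOC)c([Li])c2OCOC)c(OCOC)c1[Li] | intermediate
20 | (S)-1-[3-acetyl-4-methoxy-2,6-bis(methoxymethoxy)-5-(3-methylbut-2-enyl)phenyl]-1-[3-acetyl-2,4,6-tris(methoxymethoxy)-5-(3-methylbut-2-enyl)phenyl]-3-methylbutane | COc1c(CC=C(C)C)c(OCOC)c([C@H](CC(C)C)c2c(OCOC)c(CC=C(C)C)c(OCOC)c(C(C)=O)c2OCOC)c(OCOC)c1C(C)=O | intermediate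
21 | 1-[3-[(1R)-1-[3-acetyl-2,6-dihydroxy-4-methoxy-5-(3-methylbut-2-enyl)phenyl]-3-methylbutyl]-2,4,6-trihydroxy-5-(3-methylbut-2-enyl)phenyl]ethanone | COc1c(CC=C(C)C)c(O)c([C@H](CC(C)C)c2c(O)c(CC=C(C)C)c(O)c(C(C)=O)c2O)c(O)c1C(C)=O | target

**Step count and risk**

Total step count: 9. Longest linear sequence: 7 (steps 2, 3, 5, 6, 7, 8, 9; the branch through step 1 is equally long).

The three steps most likely to fail are 5, 8 and 9.

Step 5 is the riskiest.
- The neutral hydrazone may be too weak or too bulky a nucleophile for the strongly stabilised, tetra-ortho-substituted methide.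
- Friedel–Crafts self-alkylation of the electron-rich rings may compete.
- The enantioselectivity is unproven.

The fallback sets out from 7 and 12 and comes back at 15. It keeps the same bond and the same polarity but gives up catalysis. Carbinol 7 is dehydrated (MgSO4, 1 mol % PPTS, CH2Cl2) and the o-quinone methide 13 is isolated. Hydrazone 12 is deprotonated with n-BuLi in THF at −78 °C to the lithium azo-anion F1, a much stronger carbon nucleophile that needs no acid. Its conjugate addition to 13 gives the racemic trityl diazene F2, which on warming with PhSH gives the racemic phenol F3. F3 is carbamoylated with (S)-1-phenylethyl isocyanate, and the diastereomers are separated by crystallisation or chromatography. The (S,S)-carbamate F4 is cleaved with K2CO3/MeOH to return 15.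

Step 8 can fail in three ways.
- n-BuLi may deprotonate the doubly activated prenyl CH2.
- The hindered aryllithium may enolise the Weinreb amide.
- The double acylation may stay incomplete.

The fallback sets out from 16 and comes back at 20. It inverts the order so that butyllithium never meets a prenyl group. Dilithioarene 17 (from 16 as in step 7) is quenched with acetaldehyde to the bis(1-hydroxyethyl) compound F5. n-BuLi (4.5 equiv) converts F5 to the dialkoxide dilithioarene F6, whose alkoxides act as acetyl groups protected in situ. Cu-catalysed prenylation gives the bis-prenyl diol F7, and Dess–Martin oxidation of both benzylic alcohols gives 20.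

Step 9 can fail through acid-induced chroman formation from the prenyl and ortho-OH pairs. It can also fail through partial racemisation, because five hindered MOM groups need prolonged acid.

The fallback sets out from 16 and comes back at 21. It uses the acid before any prenyl group exists. Dilithioarene 17 is acylated with N-methoxy-N-methylacetamide to the bis-acetyl pentakis-MOM ether F8. HCl/MeOH then gives the bis-acetyl pentaphenol F9. Twofold phenolate C-prenylation (prenyl bromide 2.2 equiv, aq KOH, 0 °C) at the single free ring carbon of each acylphloroglucinol ring gives 21.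

**Further compounds**
F1 | step 5 | lithium azo-anion of 12 | CC(C)C=N[N-]C(c1ccccc1)(c1ccccc1)c1ccccc1.[Li+]
F2 | step 5 | racemic trityl diazene (stereoisomer mixture of 14) | COc1cc(OCOC)c(C(C(N=NC(c2ccccc2)(c2ccccc2)c2ccccc2)C(C)C)c2c(O)cc(OCOC)cc2OCOC)c(OCOC)c1
F3 | step 5 | racemic 2-{1-[4-methoxy-2,6-bis(methoxymethoxy)phenyl]-3-methylbutyl}-3,5-bis(methoxymethoxy)phenol | COc1cc(OCOC)c(C(CC(C)C)c2c(O)cc(OCOC)cc2OCOC)c(OCOC)c1
F4 | step 5 | N-[(1S)-1-phenylethyl]carbamate of (R)-15 | COc1cc(OCOC)c([C@H](CC(C)C)c2c(OC(=O)N[C@@H](C)c3ccccc3)cc(OCOC)cc2OCOC)c(OCOC)c1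
F5 | step 8 | 3,3'-bis(1-hydroxyethyl) derivative of 16 (carbinol epimers) | COc1c(C(C)O)c(OCOC)c([C@H](CC(C)C)c2c(OCOC)c(C(C)O)c(OCOC)cc2OCOC)c(OCOC)c1
F6 | step 8 | dilithium dialkoxide of F5 lithiated at the last ring CH of each arene | COc1c(C(C)O[Li])c(OCOC)c([C@H](CC(C)C)c2c(OCOC)c(C(C)O[Li])c(OCOC)c([Li])c2OCOC)c(OCOC)c1[Li]
F7 | step 8 | bis(1-hydroxyethyl) bis-prenyl pentakis-MOM ether (carbinol epimers) | COc1c(C(C)O)c(OCOC)c([C@H](CC(C)C)c2c(OCOC)c(C(C)O)c(OCOC)c(CC=C(C)C)c2OCOC)c(OCOC)c1CC=C(C)C
F8 | step 9 | (S)-3,3'-diacetyl derivative of 16 | COc1c(C(C)=O)c(OCOC)c([C@H](CC(C)C)c2c(OCOC)c(C(C)=O)c(OCOC)cc2OCOC)c(OCOC)c1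
F9 | step 9 | (R)-bis-acetyl pentaphenol (target lacking both prenyl groups) | COc1c(C(C)=O)c(O)c([C@H](CC(C)C)c2c(O)c(C(C)=O)c(O)cc2O)c(O)c1
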